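The data are calculated for substances that don't exist, noise included.

A chain needs a beginning, so one chain is counted for each pre-initiator charged, and amounts are reckoned as fractions of their charge.

| flask | free monomer | protic impurity | pre-initiator | remark | time |
|---|---|---|---|---|---|
| ash | 0.57 M | 0.285 M | 0.1 mol% | run made earlier |  |
| birch | 0.57 M | 0.285 M | 0.44 mol% | run made earlier |  |
| south-east | 0.57 M | 0.285 M | 0.5 mol% |  | 6.0 d |
| south | 0.57 M | 0.285 M | 0.12 mol% |  | 6.0 d |

| run | time / d | monomer in chains / % |
|---|---|---|
| ash | 0.167 | 0 |
| ash | 0.500 | 2.6 |
| ash | 0.833 | 3.0 |
| ash | 1.25 | 3.2 |
| ash | 1.67 | 8.9 |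
| ash | 2.50 | 13.3 |
| ash | 3.00 | 19.5 |
| birch | 0.250 | 1.6 |
| birch | 0.333 | 0.8 |
| birch | 0.500 | 4.9 |
| birch | 0.833 | 11.3 |
| birch | 1.25 | 21.5 |
| birch | 2.08 | 36.8 |
| birch | 3.00 | 49.8 |

(each reading ± 1 percentage point)

* which of the two ends with the longer chains by the average number of monomer units in a chain (chains begun, living or dead) ("neither" if they lie within 10 %) (south-east / south / neither)
* average number of monomer units in a chain (chains begun, living or dead) at the end, south-east
* average number of monomer units in a chain (chains begun, living or dead) at the end, south

- the average divides the monomer in chains by the number of chains begun, living and dead together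
- the earlier runs do not show the number of chains; that part of a forecast is a guess

The ledger below is a reckoning of its own, made from the two earlier runs: it books the pre-initiator into chains, then the free monomer into those chains.

1. Chains. South-east has 200 as its full-book length, the monomer units per chain with one chain per pre-initiator and the whole charge of free monomer in chains. South has 833. The readings do not show the chain count, so this entry is a guess.

2. Monomer. The fraction not in chains is taken to fall as exp(−s·(time − lag)). The birch readings from 1.25 d to 3.00 d give s = 0.255 d⁻¹ and a lag of 0.302 d. The ash readings from 1.67 d to 3.00 d give 0.0930 d⁻¹ and 0.668 d. Between these runs, s goes with the loading to the power 0.682, a reading that carries their scatter. Scaling from the nearer run, south-east has 0.279 d⁻¹ and reaches 79.6 % in chains at 6.0 d; south has 0.105 d⁻¹ and reaches 43.0 %.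

3. Closing. The fraction in chains times the full-book length gives 159 for south-east and 358 for south, so on this ledger south ends longer.

The forecast also names south, with 170 (60 to 450) for south-east, higher than this ledger, and 360 (90 to 1000) for south. Of its count it says: “I assume about one chain per pre-initiator, which is a guess”.

The simulation gives 185 for south-east and 363 for south, so south ends longer.

    protic impurity + free monomer → quenched substrate (k = 0.0420 M⁻¹ h⁻¹)
    free monomer + initiator → living end + monomer in chains (k = 0.0593 M⁻¹ h⁻¹)
    free monomer + living end → monomer in chains + living end, rate k3*[living end]*[free monomer] (k = 14.0 M⁻¹ h⁻¹)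
    pre-initiator → initiator (k = 0.233 h⁻¹)

South-east holds 66.8 % monomer in chains after 6.00 d; times the full-book length that is 134, and its living end stands at 72.0 % of the pre-initiator charged. The neighbouring flask is south-east read at 40 h. The exponential gives 31.7 % in chains there, and the flask holds 32.3 %. Times the full-book length that is 64.6, and the flask's average is 115. The ratio of these two is 56.1 %, and its living end is 56.1 % of the pre-initiator charged.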